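The five-membered ring of the trans-fused hydroazulene is disconnected between C-3, the tertiary carbinol carbon bearing isopropyl, and the ring-fusion methine C-3a. A SmI2 ketyl–olefin cyclisation of an acyclic isopropyl ketone onto the vinyl group on the quaternary carbon C-8a closes this cyclopentane, sets C-3 and C-3a in one operation, and the alkylsamarium formed is oxygenated to give the C-4 hydroxymethyl handle. The step exploits the trans arrangement of the C-3 hydroxyl and the C-3a–C-4 bond on the five-membered ring, the signature of a ketyl 5-exo closure. The precursor comes from an asymmetric allylboration of crotonaldehyde with a neryl boronate; ring-closing metathesis later forms the seven-membered ring.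

Key step: step 6

Remark: locants are those of the hexahydroazulene core of the target (C-1 and C-2 methylenes, C-3 carbinol carbon, C-3a ring-fusion CH, C-4 aroyloxy carbon, C-5 CH2, C-6 methyl-bearing alkene carbon, C-7 alkene CH, C-8 isovaleryloxy carbon, C-8a quaternary methyl carbon) and are kept for the same atoms in all precursors.

Step 1
Reactants: 1 nerol
Product: 2 neryl pinacol boronate
Conditions: B2pin2, Pd(MeCN)4(BF4)2 (5 mol %), DMSO/MeOH, rt
Reagents that add atoms: bis(pinacolato)diboron, CC1(C)OB(OC1(C)C)B1OC(C)(C)C(C)(C)O1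
Why: Palladium-catalysed direct borylation of an allylic alcohol through a π-allyl intermediate should give the linear allylboronate with the Z-trisubstituted alkene retained, because syn/anti exchange would have to pass through the tertiary terminus; no stereocentre is formed.

Step 2
Reactants: 2 neryl pinacol boronate; 3 (E)-crotonaldehyde
Product: 5 (2E,4S,5S)-5-ethenyl-5,9-dimethyldeca-2,8-dien-4-ol, via pinacol borate ester 4 (not isolated)
Conditions: (R)-TRIP [(R)-3,3'-bis(2,4,6-triisopropylphenyl)-1,1'-binaphthyl-2,2'-diyl hydrogen phosphate] (5 mol %), 4 Å MS, toluene, −30 °C; aq. NaHCO3 work-up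
Reagents that add atoms: none
Why: Chiral phosphoric acid-catalysed allylboration through a closed six-membered chair: the Z-boronate places its methyl group equatorial and the chain axial, so the new hydroxyl (C-8) ends anti to the methyl of the new quaternary carbon (C-8a), and the (R)-acid should direct attack to the Re face of the enal.

Step 3
Reactants: 5 (2E,4S,5S)-5-ethenyl-5,9-dimethyldeca-2,8-dien-4-ol
Product: 6 tert-butyldimethylsilyl ether of 5
Conditions: TBSOTf, 2,6-lutidine, CH2Cl2, −78 → 0 °C
Reagents that add atoms: tert-butyldimethylsilyl trifluoromethanesulfonate, CC(C)(C)[Si](C)(C)OS(=O)(=O)C(F)(F)F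
Why: Silylation with the silyl triflate should protect the hindered secondary allylic alcohol and make the C-8 substituent clearly larger than the neighbouring methyl, which is needed in step 6; no stereocentre changes.

Step 4
Reactants: 6 tert-butyldimethylsilyl ether of 5
Product: 7 8,9-epoxide of 6 (both epoxide epimers)
Conditions: mCPBA (1.05 equiv), NaHCO3, CH2Cl2, −10 °C
Reagents that add atoms: 3-chloroperoxybenzoic acid, OOC(=O)c1cccc(Cl)c1
Why: Prilezhaev epoxidation should select the electron-rich trisubstituted alkene over the hindered vinyl and the inductively deactivated propenyl group; the new epoxide stereocentre is uncontrolled and is destroyed in step 5.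

Step 5
Reactants: 7 8,9-epoxide of 6
Product: 8 (6S,7S,8E)-7-(tert-butyldimethylsilyloxy)-6-ethenyl-2,6-dimethyldec-8-en-3-one
Conditions: BF3·OEt2 (0.2 equiv), CH2Cl2, −78 °C
Reagents that add atoms: none
Why: Meinwald rearrangement: Lewis-acid opening at the tertiary C–O bond followed by a 1,2-hydride shift from the adjacent carbon should give the isopropyl ketone (the future C-3), with C-8 and C-8a untouched.

Step 6
Reactants: 8 (6S,7S,8E)-7-(tert-butyldimethylsilyloxy)-6-ethenyl-2,6-dimethyldec-8-en-3-one
Product: 10 (1S,2S,3S)-3-[(1S,2E)-1-(tert-butyldimethylsilyloxy)but-2-en-1-yl]-2-(hydroxymethyl)-3-methyl-1-(propan-2-yl)cyclopentan-1-ol, via alkylsamarium alkoxide 9 (not isolated)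
Conditions: SmI2 (3 equiv), HMPA (12 equiv), THF, no proton source, 0 °C → rt; then dry O2, −78 °C → rt; aq. NH4Cl
Reagents that add atoms: dioxygen, O=O
Why: SmI2/HMPA reduces the ketone to a samarium ketyl whose carbon adds to the internal carbon of the vinyl group, forming the C-3–C-3a bond; the primary radical is reduced to alkylsamarium 9 (trivalent samarium), which O2 converts into the primary alkoxide. The closest known reaction type is the SmI2/HMPA reductive cyclisation of unactivated olefinic ketones with electrophilic capture of the resulting organosamarium. The only ring closed is the cyclopentane, in the 5-exo-trig mode. The C-3 configuration follows from the anti preference of ketyl–olefin cyclisations (the HMPA-solvated O–Sm group turns away from the alkene, so the hydroxyl ends trans to the new CH2O group and the isopropyl group cis); the C-3a configuration relative to the existing quaternary C-8a follows from the chair-like 5-exo transition state, in which the branched silyloxybutenyl group sits pseudo-equatorial and the methyl group pseudo-axial, so that group ends trans to the new CH2O group. The step needs 5-exo closure onto the vinyl group in preference to 6-exo attack on the propenyl group, and survival of the alkylsamarium until oxygenation; the terminal, five-atom-distant vinyl group against the 1,2-disubstituted, six-atom-distant propenyl group secures the first, and the absence of proton sources and ester groups secures the second.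

Step 7
Reactants: 10 (1S,2S,3S)-3-[(1S,2E)-1-(tert-butyldimethylsilyloxy)but-2-en-1-yl]-2-(hydroxymethyl)-3-methyl-1-(propan-2-yl)cyclopentan-1-ol
Product: 11 (1R,2S,5S)-5-[(1S,2E)-1-(tert-butyldimethylsilyloxy)but-2-en-1-yl]-2-hydroxy-5-methyl-2-(propan-2-yl)cyclopentane-1-carbaldehyde
Conditions: TEMPO (10 mol %), PhI(OAc)2, CH2Cl2, rt
Reagents that add atoms: none
Why: Oxoammonium (TEMPO) oxidation should convert only the primary alcohol to the aldehyde, the tertiary alcohol being inert; the neutral conditions should spare the β-hydroxy aldehyde from retro-aldol cleavage, and no stereocentre is touched (the descriptor at the ring CH changes by priority only).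

Step 8
Reactants: 11 cyclopentanecarbaldehyde; 12 methallyl pinacol boronate
Product: 14 (1S,2S,3S)-3-[(1S,2E)-1-(tert-butyldimethylsilyloxy)but-2-en-1-yl]-2-[(1R)-1-hydroxy-3-methylbut-3-en-1-yl]-3-methyl-1-(propan-2-yl)cyclopentan-1-ol, via pinacol borate ester 13 (not isolated)
Conditions: (R)-TRIP (10 mol %), 4 Å MS, toluene, −30 → 0 °C; aq. NaHCO3 work-up
Reagents that add atoms: none
Why: Chiral phosphoric acid-catalysed allylboration through a closed chair: the (R)-acid should deliver the methallyl group to the Re face of the aldehyde, which is also the face the substrate should prefer because the boron-bound carbonyl oxygen turns towards the methyl-bearing C-8a side and away from the isopropyl-bearing C-3 side while the nucleophile passes the C-3a hydrogen, giving the (R)-carbinol at C-4.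

Step 9
Reactants: 14 homoallylic alcohol; 15 4-acetoxybenzoyl chloride
Product: 16 4-acetoxybenzoate of 14 at the secondary (C-4) hydroxyl
Conditions: Et3N, DMAP (cat.), CH2Cl2, 0 °C → rt
Reagents that add atoms: none
Why: DMAP-catalysed acylation should esterify the only secondary hydroxyl while the tertiary C-3 hydroxyl stays free; the C-4 configuration is retained because the C–O bond is not broken.

Step 10
Reactants: 16 4-acetoxybenzoate of 14
Product: 17 (3S,3aS,4R,8S,8aS)-8-(tert-butyldimethylsilyloxy)-3-hydroxy-6,8a-dimethyl-3-(propan-2-yl)-1,2,3,3a,4,5,8,8a-octahydroazulen-4-yl 4-acetoxybenzoate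
Conditions: second-generation Hoveyda–Grubbs catalyst RuCl2(H2IMes)(=CH-C6H4-2-OiPr) (10 mol %), toluene, 80 °C
Reagents that add atoms: none
Why: Ring-closing metathesis between the propenyl group and the 1,1-disubstituted alkene should form the trisubstituted C-6=C-7 alkene of the seven-membered ring with loss of propene; the trans arrangement of the two arms on the cyclopentane fixes the trans ring fusion and no stereocentre is created.

Step 11
Reactants: 17 silyl-protected bicyclic ester
Product: 18 (3S,3aS,4R,8S,8aS)-3,8-dihydroxy-6,8a-dimethyl-3-(propan-2-yl)-1,2,3,3a,4,5,8,8a-octahydroazulen-4-yl 4-acetoxybenzoate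
Conditions: HF·pyridine, THF/pyridine, 0 °C → rt
Reagents that add atoms: none
Why: Fluoride-mediated desilylation under mildly acidic conditions should free the C-8 hydroxyl without touching the benzoate or the phenolic acetate; no stereocentre is affected.

Step 12
Reactants: 18 C-8 alcohol; 19 3-methylbutanoic anhydride
Product: 20 (3S,3aS,4R,8S,8aS)-3-hydroxy-6,8a-dimethyl-8-(3-methylbutanoyloxy)-3-(propan-2-yl)-1,2,3,3a,4,5,8,8a-octahydroazulen-4-yl 4-acetoxybenzoate
Conditions: Et3N, DMAP, CH2Cl2, rt
Reagents that add atoms: none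
Why: DMAP-catalysed acylation should esterify the secondary allylic C-8 hydroxyl, the tertiary C-3 hydroxyl again remaining free; configuration at C-8 is retained.

Step 13
Reactants: 20 phenolic acetate of the target
Product: 21 (3S,3aS,4R,8S,8aS)-3-hydroxy-6,8a-dimethyl-8-(3-methylbutanoyloxy)-3-(propan-2-yl)-1,2,3,3a,4,5,8,8a-octahydroazulen-4-yl 4-hydroxybenzoate
Conditions: NH4OAc, MeOH/H2O (4:1), rt
Reagents that add atoms: none
Why: Chemoselective solvolysis of the aryl acetate, whose phenoxide leaving group makes it far more reactive than the two alkyl esters, should release the phenol without acyl loss or migration elsewhere.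

Compound list
1 | nerol, (2Z)-3,7-dimethylocta-2,6-dien-1-ol | CC(C)=CCC/C(C)=C\CO | starting material
2 | neryl pinacol boronate, 2-[(2Z)-3,7-dimethylocta-2,6-dien-1-yl]-4,4,5,5-tetramethyl-1,3,2-dioxaborolane | CC(C)=CCC/C(C)=C\CB1OC(C)(C)C(C)(C)O1 | intermediate
3 | (E)-crotonaldehyde, (2E)-but-2-enal | C/C=C/C=O | starting material
4 | pinacol borate ester of 5 (O–B bond at the new carbinol) | C/C=C/[C@H](OB1OC(C)(C)C(C)(C)O1)[C@@](C=C)(C)CCC=C(C)C | intermediate (not isolated)
5 | (2E,4S,5S)-5-ethenyl-5,9-dimethyldeca-2,8-dien-4-ol (hydroxyl anti to the quaternary methyl) | C/C=C/[C@H](O)[C@@](C=C)(C)CCC=C(C)C | intermediate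
6 | tert-butyldimethylsilyl ether of 5 | C/C=C/[C@H](O[Si](C)(C)C(C)(C)C)[C@@](C=C)(C)CCC=C(C)C | intermediate
7 | 8,9-epoxide of 6, both epimers at the epoxide CH | C/C=C/[C@H](O[Si](C)(C)C(C)(C)C)[C@@](C=C)(C)CCC1OC1(C)C | intermediate
8 | (6S,7S,8E)-7-(tert-butyldimethylsilyloxy)-6-ethenyl-2,6-dimethyldec-8-en-3-one | C/C=C/[C@H](O[Si](C)(C)C(C)(C)C)[C@@](C=C)(C)CCC(=O)C(C)C | intermediate
9 | cyclised alkylsamarium alkoxide: diiodosamarium on the new CH2 and on the tertiary oxygen (trivalent samarium) | C/C=C/[C@H](O[Si](C)(C)C(C)(C)C)[C@@]1(C)CC[C@](O[Sm](I)I)(C(C)C)[C@@H]1C[Sm](I)I | intermediate (not isolated)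
10 | (1S,2S,3S)-3-[(1S,2E)-1-(tert-butyldimethylsilyloxy)but-2-en-1-yl]-2-(hydroxymethyl)-3-methyl-1-(propan-2-yl)cyclopentan-1-ol; OH trans to CH2OH and cis to the silyloxybutenyl group, methyl cis to CH2OH | C/C=C/[C@H](O[Si](C)(C)C(C)(C)C)[C@@]1(C)CC[C@](O)(C(C)C)[C@@H]1CO | intermediate
11 | (1R,2S,5S)-5-[(1S,2E)-1-(tert-butyldimethylsilyloxy)but-2-en-1-yl]-2-hydroxy-5-methyl-2-(propan-2-yl)cyclopentane-1-carbaldehyde | C/C=C/[C@H](O[Si](C)(C)C(C)(C)C)[C@@]1(C)CC[C@](O)(C(C)C)[C@@H]1C=O | intermediate
12 | methallyl pinacol boronate, 4,4,5,5-tetramethyl-2-(2-methylprop-2-en-1-yl)-1,3,2-dioxaborolane | CC(=C)CB1OC(C)(C)C(C)(C)O1 | starting material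
13 | pinacol borate ester of 14 (O–B bond at the new C-4 carbinol) | C/C=C/[C@H](O[Si](C)(C)C(C)(C)C)[C@@]1(C)CC[C@](O)(C(C)C)[C@@H]1[C@H](OB2OC(C)(C)C(C)(C)O2)CC(C)=C | intermediate (not isolated)
14 | (1S,2S,3S)-3-[(1S,2E)-1-(tert-butyldimethylsilyloxy)but-2-en-1-yl]-2-[(1R)-1-hydroxy-3-methylbut-3-en-1-yl]-3-methyl-1-(propan-2-yl)cyclopentan-1-ol | C/C=C/[C@H](O[Si](C)(C)C(C)(C)C)[C@@]1(C)CC[C@](O)(C(C)C)[C@@H]1[C@H](O)CC(C)=C | intermediate
15 | 4-acetoxybenzoyl chloride | CC(=O)Oc1ccc(cc1)C(Cl)=O | starting material
16 | 4-acetoxybenzoate of 14 at the secondary C-4 hydroxyl | C/C=C/[C@H](O[Si](C)(C)C(C)(C)C)[C@@]1(C)CC[C@](O)(C(C)C)[C@@H]1[C@H](OC(=O)c2ccc(OC(C)=O)cc2)CC(C)=C | intermediate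
17 | (3S,3aS,4R,8S,8aS)-8-(tert-butyldimethylsilyloxy)-3-hydroxy-6,8a-dimethyl-3-(propan-2-yl)-1,2,3,3a,4,5,8,8a-octahydroazulen-4-yl 4-acetoxybenzoate | CC1=C[C@H](O[Si](C)(C)C(C)(C)C)[C@@]2(C)CC[C@](O)(C(C)C)[C@@H]2[C@H](OC(=O)c2ccc(OC(C)=O)cc2)C1 | intermediate
18 | (3S,3aS,4R,8S,8aS)-3,8-dihydroxy-6,8a-dimethyl-3-(propan-2-yl)-1,2,3,3a,4,5,8,8a-octahydroazulen-4-yl 4-acetoxybenzoate | CC1=C[C@H](O)[C@@]2(C)CC[C@](O)(C(C)C)[C@@H]2[C@H](OC(=O)c2ccc(OC(C)=O)cc2)C1 | intermediate
19 | 3-methylbutanoic (isovaleric) anhydride | CC(C)CC(=O)OC(=O)CC(C)C | starting material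
20 | (3S,3aS,4R,8S,8aS)-3-hydroxy-6,8a-dimethyl-8-(3-methylbutanoyloxy)-3-(propan-2-yl)-1,2,3,3a,4,5,8,8a-octahydroazulen-4-yl 4-acetoxybenzoate | CC1=C[C@H](OC(=O)CC(C)C)[C@@]2(C)CC[C@](O)(C(C)C)[C@@H]2[C@H](OC(=O)c2ccc(OC(C)=O)cc2)C1 | intermediate
21 | (3S,3aS,4R,8S,8aS)-3-hydroxy-6,8a-dimethyl-8-(3-methylbutanoyloxy)-3-(propan-2-yl)-1,2,3,3a,4,5,8,8a-octahydroazulen-4-yl 4-hydroxybenzoate | CC1=C[C@H](OC(=O)CC(C)C)[C@@]2(C)CC[C@](O)(C(C)C)[C@@H]2[C@H](OC(=O)c2ccc(O)cc2)C1 | target

Total step count: 13. Longest linear sequence: 13 steps, from nerol (1) to 21.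

Steps most likely to fail

Step 6 (key step). The carbon–samarium bond may be protonated, or may give peroxide-derived mixtures, before clean C–O bond formation with O2, so that the C-4 oxygen is not installed. The fallback sets out from 8 and comes back at 11. The same SmI2/HMPA cyclisation is quenched with diphenyl disulfide, which should give the phenyl sulfide F1. Oxidation with NaIO4 in aqueous methanol should give the sulfoxide F2. A Pummerer rearrangement with trifluoroacetic anhydride and 2,6-lutidine should give the α-trifluoroacetoxy sulfide F3, which aqueous NaHCO3 hydrolyses to aldehyde 11.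

Step 8. Facial selectivity in the addition to the hindered aldehyde may be poor if the catalysed pathway is slow and the uncatalysed background addition takes over. The fallback sets out from 11 and comes back at 17. Methallylmagnesium chloride in THF at −78 °C should give the C-4 epimeric alcohols F4. Dess–Martin periodinane should oxidise both epimers to the single β-hydroxy ketone F5. Ring-closing metathesis under the conditions of step 10 should give the bicyclic ketone F6. NaBH4 in MeOH at −20 °C, with hydride entering from the ring face opposite to the angular methyl and the isopropyl group, should give the bicyclic alcohol F7. Acylation of F7 with 15 under the conditions of step 9 gives 17.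

Step 5. The cationic rearrangement may take other courses: alkyl shift to an aldehyde, proton loss to an allylic alcohol, or Lewis-acid loss of the allylic silyl ether. The fallback sets out from 7 and comes back at 8. Periodic acid (H5IO6) in THF/water should cleave the epoxide to the aldehyde F8 with loss of acetone. Isopropylmagnesium chloride at −78 °C should give the secondary alcohol F9. Dess–Martin oxidation then gives ketone 8.

Further compounds
F1 | step 6 | phenyl sulfide, the analogue of 10 with CH2SPh in place of CH2OH | C/C=C/[C@H](O[Si](C)(C)C(C)(C)C)[C@@]1(C)CC[C@](O)(C(C)C)[C@@H]1CSc2ccccc2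
F2 | step 6 | sulfoxide of F1 (both epimers at sulfur) | C/C=C/[C@H](O[Si](C)(C)C(C)(C)C)[C@@]1(C)CC[C@](O)(C(C)C)[C@@H]1CS(=O)c2ccccc2
F3 | step 6 | α-trifluoroacetoxy sulfide from the Pummerer rearrangement of F2 (both epimers at the new carbon) | C/C=C/[C@H](O[Si](C)(C)C(C)(C)C)[C@@]1(C)CC[C@](O)(C(C)C)[C@@H]1C(OC(=O)C(F)(F)F)Sc2ccccc2
F4 | step 8 | C-4 epimeric mixture of homoallylic alcohols (14 and its C-4 epimer) | C/C=C/[C@H](O[Si](C)(C)C(C)(C)C)[C@@]1(C)CC[C@](O)(C(C)C)[C@@H]1C(O)CC(C)=C
F5 | step 8 | β-hydroxy ketone, the C-4 ketone corresponding to 14 | C/C=C/[C@H](O[Si](C)(C)C(C)(C)C)[C@@]1(C)CC[C@](O)(C(C)C)[C@@H]1C(=O)CC(C)=C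
F6 | step 8 | bicyclic ketone, (3S,3aR,8S,8aS)-8-(tert-butyldimethylsilyloxy)-3-hydroxy-6,8a-dimethyl-3-(propan-2-yl)-2,3,3a,5,8,8a-hexahydroazulen-4(1H)-one | CC1=C[C@H](O[Si](C)(C)C(C)(C)C)[C@@]2(C)CC[C@](O)(C(C)C)[C@@H]2C(=O)C1
F7 | step 8 | bicyclic alcohol, (3S,3aS,4R,8S,8aS)-8-(tert-butyldimethylsilyloxy)-6,8a-dimethyl-3-(propan-2-yl)-1,2,3,3a,4,5,8,8a-octahydroazulene-3,4-diol | CC1=C[C@H](O[Si](C)(C)C(C)(C)C)[C@@]2(C)CC[C@](O)(C(C)C)[C@@H]2[C@H](O)C1
F8 | step 5 | (4S,5S,6E)-5-(tert-butyldimethylsilyloxy)-4-ethenyl-4-methyloct-6-enal | C/C=C/[C@H](O[Si](C)(C)C(C)(C)C)[C@@](C=C)(C)CCC=O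
F9 | step 5 | (6S,7S,8E)-7-(tert-butyldimethylsilyloxy)-6-ethenyl-2,6-dimethyldec-8-en-3-ol (both carbinol epimers) | C/C=C/[C@H](O[Si](C)(C)C(C)(C)C)[C@@](C=C)(C)CCC(O)C(C)C
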